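**Retrosynthetic overview**
- Floranol ⇐ aromatic Claisen ([3,3]) rearrangement of the 7-O-(1,1-dimethylallyl) ether of the 8-unsubstituted dihydroflavonol; this forms the C8–prenyl bond last, and the C6 methoxy group blocks the other ortho site.
- Ring C ⇐ intramolecular Mitsunobu etherification (O1–C2, inversion) of a threo 2,3-dihydroxy ketone in which O1–H is the only free phenol.
- Dihydroxy ketone ⇐ ortho-lithiated ring A (from 2-methoxyresorcinol, O1 introduced by C–H borylation/oxidation) plus a ring B dioxolane ester.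
- Dioxolane ester ⇐ L-tartrate acetonide by decarboxylative nickel arylation; C3 is bought, C2 is set trans to it and inverted at ring closure.
- Ring order: rings A and B are bought aromatic rings, ring C is closed in step 8, the prenyl group is added in steps 10 and 11.

Assumption: tert-butyl 2-methylbut-3-en-2-yl carbonate is taken as a bought reagent (otherwise one step from 2-methylbut-3-en-2-ol and Boc2O).

**Step 1**
Reactants: 1 2-methoxybenzene-1,3-diol
Product: 2 2-methoxy-1,3-bis[(4-methylbenzyl)oxy]benzene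
Conditions: 4-methylbenzyl bromide (2.2 equiv), K2CO3, DMF, 60 °C
Reagents that add atoms: 4-methylbenzyl bromide, Cc1ccc(CBr)cc1
Why: Williamson etherification of both phenols; the para-methyl groups leave every C–H of the protecting group ortho to a substituent, which keeps them out of the C–H borylation that follows.

**Step 2**
Reactants: 2 2-methoxy-1,3-bis[(4-methylbenzyl)oxy]benzene
Product: 4 4-methoxy-3,5-bis[(4-methylbenzyl)oxy]phenol, via aryl pinacol boronate 3 (not isolated)
Conditions: B2pin2, [Ir(OMe)(cod)]2 (1.5 mol%), 4,4'-di-tert-butyl-2,2'-bipyridine (3 mol%), THF, 80 °C; evaporate; then KHSO5 (as 2KHSO5·KHSO4·K2SO4), acetone/H2O, rt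
Reagents that add atoms: bis(pinacolato)diboron, CC1(C)OB(OC1(C)C)B1OC(C)(C)C(C)(C)O1 (kept only in 3); potassium peroxymonosulfate, [K+].[O-]S(=O)(=O)OO (the new oxygen)
Why: Sterically governed iridium-catalysed C–H borylation goes to the only ring C–H with two hydrogen neighbours (para to OMe), and boronate oxidation then gives the phenol that becomes O1, now distinct from the two flanking oxygens.

**Step 3**
Reactants: 4 4-methoxy-3,5-bis[(4-methylbenzyl)oxy]phenol
Product: 5 2-methoxy-5-(methoxymethoxy)-1,3-bis[(4-methylbenzyl)oxy]benzene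
Conditions: NaH, MOMCl, THF/DMF, 0 °C
Reagents that add atoms: chloromethyl methyl ether, COCCl
Why: Williamson O-alkylation of the sodium phenoxide; the MOM ether is the later ortho-director and the only acid-labile aryl ether on ring A.

**Step 4**
Reactants: 6 dimethyl (4R,5R)-2,2-dimethyl-1,3-dioxolane-4,5-dicarboxylate (from L-tartaric acid)
Product: 7 (4R,5R)-5-(methoxycarbonyl)-2,2-dimethyl-1,3-dioxolane-4-carboxylic acid
Conditions: KOH (1.0 equiv), MeOH, 0 °C to rt; then aq HCl to pH 2
Reagents that add atoms: potassium hydroxide, [K+].[OH-]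
Why: Mono-saponification of the C2-symmetric diester (either ester gives the same acid); cold, one-equivalent conditions do not epimerise the trans-dioxolane.

**Step 5**
Reactants: 7 (4R,5R)-5-(methoxycarbonyl)-2,2-dimethyl-1,3-dioxolane-4-carboxylic acid; 8 1-(benzyloxy)-2-bromobenzene
Product: 11 methyl (4R,5S)-5-[2-(benzyloxy)phenyl]-2,2-dimethyl-1,3-dioxolane-4-carboxylate, via phthalimidoyl ester 9 (not isolated), via arylzinc chloride 10 (not isolated)
Conditions: 7, N-hydroxyphthalimide, DIC, DMAP (cat.), CH2Cl2, rt (9, used crude); separately 8, Mg, LiCl, ZnCl2, THF, rt (10); then NiCl2(dme) (20 mol%), 4,4'-di-tert-butyl-2,2'-bipyridine (40 mol%), THF/DMF, rt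
Reagents that add atoms: N-hydroxyphthalimide, ON1C(=O)c2ccccc2C1=O (kept only in 9); zinc chloride, Cl[Zn]Cl (kept only in 10)
Why: Decarboxylative Negishi-type cross-coupling of a redox-active ester; the dioxolanyl radical is captured by the achiral aryl-nickel species anti to the neighbouring ester, so the aryl-bearing centre (later C2) is set trans to the bought centre (later C3).

**Step 6**
Reactants: 5 2-methoxy-5-(methoxymethoxy)-1,3-bis[(4-methylbenzyl)oxy]benzene; 11 methyl (4R,5S)-5-[2-(benzyloxy)phenyl]-2,2-dimethyl-1,3-dioxolane-4-carboxylate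
Product: 13 {(4R,5S)-5-[2-(benzyloxy)phenyl]-2,2-dimethyl-1,3-dioxolan-4-yl}{3-methoxy-6-(methoxymethoxy)-2,4-bis[(4-methylbenzyl)oxy]phenyl}methanone, via aryllithium 12 (not isolated)
Conditions: 5, n-BuLi, TMEDA, THF, –20 °C (12); then 11, –78 to –40 °C; AcOH quench
Reagents that add atoms: n-butyllithium, [Li]CCCC (Li kept only in 12)
Why: Directed ortho-lithiation at the position flanked by OMOM and an alkoxy group (both such positions are equivalent), then acyl substitution on the ester; the hindered ketone resists a second addition, and the trans-dioxolane is the thermodynamic epimer, so the α-centre holds.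

**Step 7**
Reactants: 13 the ketone from step 6
Product: 14 (2R,3S)-3-[2-(benzyloxy)phenyl]-2,3-dihydroxy-1-{6-hydroxy-3-methoxy-2,4-bis[(4-methylbenzyl)oxy]phenyl}propan-1-one
Conditions: 3 M aq HCl, THF, 45 °C
Reagents that add atoms: none
Why: Acid hydrolysis of the MOM ether and the isopropylidene ketal frees exactly one phenol (O1–H) and the threo diol, while the benzyl-type ethers stay, so O5 cannot take part in ring closure.

**Step 8**
Reactants: 14 the diol from step 7
Product: 15 (2R,3R)-2-[2-(benzyloxy)phenyl]-3-hydroxy-6-methoxy-5,7-bis[(4-methylbenzyl)oxy]-2,3-dihydro-4H-chromen-4-one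
Conditions: PPh3, DIAD, THF (0.01 M), 0 °C to rt
Reagents that add atoms: none
Why: Intramolecular Mitsunobu etherification; the only free phenol displaces the activated benzylic hydroxyl in a six-membered SN2 closure with inversion at C2, turning the threo (2R,3S) diol into the 2,3-trans (2R,3R) dihydroflavonol, which is also the thermodynamic isomer.

**Step 9**
Reactants: 15 the protected dihydroflavonol from step 8
Product: 16 (2R,3R)-3,5,7-trihydroxy-2-(2-hydroxyphenyl)-6-methoxy-2,3-dihydro-4H-chromen-4-one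
Conditions: H2 (1 atm), Pd/C, EtOAc/MeOH, rt
Reagents that add atoms: none
Why: Catalytic hydrogenolysis of the three benzylic aryl ethers under neutral conditions; the cyclic C2–O1 bond and the aryl ketone react much more slowly and no stereocentre is touched.

**Step 10**
Reactants: 16 the tetraol from step 9
Product: 17 (2R,3R)-3,5-dihydroxy-2-(2-hydroxyphenyl)-6-methoxy-7-[(2-methylbut-3-en-2-yl)oxy]-2,3-dihydro-4H-chromen-4-one
Conditions: tert-butyl 2-methylbut-3-en-2-yl carbonate (1.1 equiv), Pd(PPh3)4 (5 mol%), THF, 0 °C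
Reagents that add atoms: tert-butyl 2-methylbut-3-en-2-yl carbonate, C=CC(C)(C)OC(=O)OC(C)(C)C
Why: Tsuji–Trost O-allylation; the tert-butoxide released on ionisation deprotonates the most acidic hydroxyl (7-OH, para to the carbonyl), and the phenoxide attacks the more substituted allyl terminus to give the tertiary ether.

**Step 11**
Reactants: 17 the 7-O-(1,1-dimethylallyl) ether from step 10
Product: 18 floranol, (2R,3R)-3,5,7-trihydroxy-2-(2-hydroxyphenyl)-6-methoxy-8-(3-methylbut-2-en-1-yl)-2,3-dihydro-4H-chromen-4-one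
Conditions: degassed toluene/DMF (10:1), 115 °C, sealed tube
Reagents that add atoms: none
Why: Aromatic Claisen rearrangement ([3,3]-sigmatropic) to the only free ortho position C8 (C6 carries OMe), then tautomerisation, gives the linear prenyl group; neutral heating leaves C3 alone and C2 stays in its preferred trans arrangement.

**Compound list**
1 | 2-methoxybenzene-1,3-diol | COc1c(O)cccc1O | starting material
2 | 2-methoxy-1,3-bis[(4-methylbenzyl)oxy]benzene | COc1c(OCc2ccc(C)cc2)cccc1OCc1ccc(C)cc1 | intermediate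
3 | 2-{4-methoxy-3,5-bis[(4-methylbenzyl)oxy]phenyl}-4,4,5,5-tetramethyl-1,3,2-dioxaborolane | COc1c(OCc2ccc(C)cc2)cc(B2OC(C)(C)C(C)(C)O2)cc1OCc1ccc(C)cc1 | intermediate (not isolated)
4 | 4-methoxy-3,5-bis[(4-methylbenzyl)oxy]phenol | COc1c(OCc2ccc(C)cc2)cc(O)cc1OCc1ccc(C)cc1 | intermediate
5 | 2-methoxy-5-(methoxymethoxy)-1,3-bis[(4-methylbenzyl)oxy]benzene | COCOc1cc(OCc2ccc(C)cc2)c(OC)c(OCc2ccc(C)cc2)c1 | intermediate
6 | dimethyl (4R,5R)-2,2-dimethyl-1,3-dioxolane-4,5-dicarboxylate | COC(=O)[C@@H]1OC(C)(C)O[C@H]1C(=O)OC | starting material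
7 | (4R,5R)-5-(methoxycarbonyl)-2,2-dimethyl-1,3-dioxolane-4-carboxylic acid | COC(=O)[C@@H]1OC(C)(C)O[C@H]1C(=O)O | intermediate
8 | 1-(benzyloxy)-2-bromobenzene | Brc1ccccc1OCc1ccccc1 | starting material
9 | 1,3-dioxoisoindolin-2-yl methyl (4R,5R)-2,2-dimethyl-1,3-dioxolane-4,5-dicarboxylate | COC(=O)[C@@H]1OC(C)(C)O[C@H]1C(=O)ON1C(=O)c2ccccc2C1=O | intermediate (not isolated)
10 | [2-(benzyloxy)phenyl]zinc chloride | Cl[Zn]c1ccccc1OCc1ccccc1 | intermediate (not isolated)
11 | methyl (4R,5S)-5-[2-(benzyloxy)phenyl]-2,2-dimethyl-1,3-dioxolane-4-carboxylate (aryl trans to ester) | COC(=O)[C@@H]1OC(C)(C)O[C@H]1c1ccccc1OCc1ccccc1 | intermediate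
12 | {3-methoxy-6-(methoxymethoxy)-2,4-bis[(4-methylbenzyl)oxy]phenyl}lithium | [Li]c1c(OCOC)cc(OCc2ccc(C)cc2)c(OC)c1OCc1ccc(C)cc1 | intermediate (not isolated)
13 | {(4R,5S)-5-[2-(benzyloxy)phenyl]-2,2-dimethyl-1,3-dioxolan-4-yl}{3-methoxy-6-(methoxymethoxy)-2,4-bis[(4-methylbenzyl)oxy]phenyl}methanone | COCOc1cc(OCc2ccc(C)cc2)c(OC)c(OCc2ccc(C)cc2)c1C(=O)[C@@H]1OC(C)(C)O[C@H]1c1ccccc1OCc1ccccc1 | intermediate
14 | (2R,3S)-3-[2-(benzyloxy)phenyl]-2,3-dihydroxy-1-{6-hydroxy-3-methoxy-2,4-bis[(4-methylbenzyl)oxy]phenyl}propan-1-one (threo) | COc1c(OCc2ccc(C)cc2)cc(O)c(c1OCc1ccc(C)cc1)C(=O)[C@H](O)[C@@H](O)c1ccccc1OCc1ccccc1 | intermediate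
15 | (2R,3R)-2-[2-(benzyloxy)phenyl]-3-hydroxy-6-methoxy-5,7-bis[(4-methylbenzyl)oxy]-2,3-dihydro-4H-chromen-4-one (2,3-trans) | COc1c(OCc2ccc(C)cc2)cc2c(c1OCc1ccc(C)cc1)C(=O)[C@H](O)[C@@H](c1ccccc1OCc1ccccc1)O2 | intermediate
16 | (2R,3R)-3,5,7-trihydroxy-2-(2-hydroxyphenyl)-6-methoxy-2,3-dihydro-4H-chromen-4-one | COc1c(O)cc2c(c1O)C(=O)[C@H](O)[C@@H](c1ccccc1O)O2 | intermediate
17 | (2R,3R)-3,5-dihydroxy-2-(2-hydroxyphenyl)-6-methoxy-7-[(2-methylbut-3-en-2-yl)oxy]-2,3-dihydro-4H-chromen-4-one | COc1c(OC(C)(C)C=C)cc2c(c1O)C(=O)[C@H](O)[C@@H](c1ccccc1O)O2 | intermediate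
18 | floranol, (2R,3R)-3,5,7-trihydroxy-2-(2-hydroxyphenyl)-6-methoxy-8-(3-methylbut-2-en-1-yl)-2,3-dihydro-4H-chromen-4-one | COc1c(O)c(CC=C(C)C)c2c(c1O)C(=O)[C@H](O)[C@@H](c1ccccc1O)O2 | target

**Step count**
Total steps: 11 (convergent). Longest linear sequence: 9 (steps 1, 2, 3, 6, 7, 8, 9, 10, 11).

**Steps most likely to fail, with fallbacks**

Step 5 (ortho-substituted arylzinc in the nickel coupling; diastereocontrol at the radical centre). The fallback sets out from 8 and comes back at 11, building the aryl carbinol by ionic chemistry from a bought glycerate instead of a radical coupling. Bromine–lithium exchange on 8 (n-BuLi, THF, –78 °C) and addition to bought methyl (S)-2,2-dimethyl-1,3-dioxolane-4-carboxylate gives the ketone (S)-[2-(benzyloxy)phenyl](2,2-dimethyl-1,3-dioxolan-4-yl)methanone F1. Felkin-controlled reduction with LiBH(s-Bu)3 at –78 °C gives the syn alcohol (S)-[2-(benzyloxy)phenyl][(S)-2,2-dimethyl-1,3-dioxolan-4-yl]methanol F2. Acid-catalysed acetonide migration (p-TsOH, acetone, rt) to the more stable trans-4,5-disubstituted dioxolane gives {(4S,5S)-5-[2-(benzyloxy)phenyl]-2,2-dimethyl-1,3-dioxolan-4-yl}methanol F3. Oxidation with TEMPO/PhI(OAc)2 in MeCN/H2O gives (4R,5S)-5-[2-(benzyloxy)phenyl]-2,2-dimethyl-1,3-dioxolane-4-carboxylic acid F4, and MeI/K2CO3 in DMF gives 11.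

Step 8 (the Mitsunobu reagent may activate the C3 hydroxyl or form an epoxide instead of the benzylic closure). The fallback sets out from 14 and comes back at 15 by an ionising, thermodynamically controlled closure instead of an SN2 displacement. TfOH (10 mol%) in CH2Cl2/(CF3)2CHOH at 0 °C ionises only the o-alkoxybenzylic hydroxyl, the free O1–H traps the cation, and the product equilibrates to the 2,3-trans isomer. New compound on the way: none F0.

Step 10 (mono-O-alkylation of a tetraol; branched versus linear ether). The fallback sets out from 16 and comes back at 17 by copper-assisted propargylic substitution and semihydrogenation instead of allylpalladium chemistry. 3-Chloro-3-methylbut-1-yne, K2CO3 (1.1 equiv), KI and CuI (cat.) in acetone at 50 °C alkylate the most acidic 7-OH to give (2R,3R)-3,5-dihydroxy-2-(2-hydroxyphenyl)-6-methoxy-7-[(2-methylbut-3-yn-2-yl)oxy]-2,3-dihydro-4H-chromen-4-one F5. H2 over Pd/CaCO3 poisoned with Pb(OAc)2, with quinoline in EtOAc, then reduces the alkyne to the alkene 17.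

**Further compounds**
F1 | step 5 | (S)-[2-(benzyloxy)phenyl](2,2-dimethyl-1,3-dioxolan-4-yl)methanone | O=C([C@@H]1COC(C)(C)O1)c1ccccc1OCc1ccccc1
F2 | step 5 | (S)-[2-(benzyloxy)phenyl][(S)-2,2-dimethyl-1,3-dioxolan-4-yl]methanol | O[C@H]([C@@H]1COC(C)(C)O1)c1ccccc1OCc1ccccc1
F3 | step 5 | {(4S,5S)-5-[2-(benzyloxy)phenyl]-2,2-dimethyl-1,3-dioxolan-4-yl}methanol | OC[C@@H]1OC(C)(C)O[C@H]1c1ccccc1OCc1ccccc1
F4 | step 5 | (4R,5S)-5-[2-(benzyloxy)phenyl]-2,2-dimethyl-1,3-dioxolane-4-carboxylic acid | OC(=O)[C@@H]1OC(C)(C)O[C@H]1c1ccccc1OCc1ccccc1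
F0 | step 8 | none | none
F5 | step 10 | (2R,3R)-3,5-dihydroxy-2-(2-hydroxyphenyl)-6-methoxy-7-[(2-methylbut-3-yn-2-yl)oxy]-2,3-dihydro-4H-chromen-4-one | COc1c(OC(C)(C)C#C)cc2c(c1O)C(=O)[C@H](O)[C@@H](c1ccccc1O)O2
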